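The route rests on reading the O1–C2 bond of the dihydrofuran ring, with its C(CH3)=CH2 neighbour on C2, as a contracted O1–C(CH3)2 linkage of a 2,2-dimethylchroman. When the C3 hydroxyl of an enantiopure trans-4-(4-methoxybenzyloxy)chroman-3-ol is turned into a triflate, ring oxygen O1 moves from the quaternary carbon to C3. This single operation shrinks the pyran ring to the furan ring, inverts that carbon to set the trans C2/C3 relationship, and releases the isopropenyl group. The precursor already carries the acetyl and methoxy groups. It comes from encecalin by enantioselective epoxidation and anti alkoxide opening at C4. Ether cleavage and stereoretentive acylation with the Z side-chain acid follow.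

Key step: step 5

Remark (stereochemistry): the target is the trans (2R,3S) diastereomer with a Z side-chain alkene (CH3 cis to the carboxyl carbon, angelate type). Chroman C3/C4 become benzofuran C2/C3, so inversion at the former and retention at the latter demand the (3R,4S)-chromanol, hence the (3R,4R)-epoxide and the (R,R) catalyst.

Remark (design of the precursor): O4 is carried as a 4-methoxybenzyl ether. An ester there would close an acyloxonium ion onto C3, an allyl ether would need zerovalent palladium (which can ionise the allylic O1–C2 bond of the product), and a silyl ether would cost extra steps. The ether is installed with alkoxide rather than acid so that C4 never becomes a free cation.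

Step 1
Reactants: 1 1-(4-hydroxy-2-methoxyphenyl)ethanone; 2 3-chloro-3-methylbut-1-yne
Product: 3 1-[2-methoxy-4-(2-methylbut-3-yn-2-yloxy)phenyl]ethanone
Conditions: K2CO3 (2 equiv), KI (0.2 equiv), CuI (2 mol %), DMF, N2, 60 °C
Reagents that add atoms: none
Why: Williamson-type O-propargylation of an acidic para-acylphenol, in which copper acetylide formation lets the tertiary propargylic chloride ionise and be captured at oxygen faster than it eliminates; no stereocentre is formed.

Step 2
Reactants: 3 1-[2-methoxy-4-(2-methylbut-3-yn-2-yloxy)phenyl]ethanone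
Product: 5 encecalin (6-acetyl-7-methoxy-2,2-dimethyl-2H-chromene), via allenylphenol 4 (not isolated)
Conditions: N,N-diethylaniline, 185 °C
Reagents that add atoms: none
Why: Aryl propargyl ether Claisen rearrangement to 4, then 1,5-hydrogen shift and 6π-oxa-electrocyclisation; the [3,3] shift should go to the open ortho carbon para to the methoxy group, because the other ortho carbon is flanked by that methoxy group, whose methyl is pushed toward it by the acetyl group.

Step 3
Reactants: 5 encecalin
Product: 6 (3R,4R)-6-acetyl-3,4-epoxy-7-methoxy-2,2-dimethylchroman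
Conditions: (R,R)-Mn(salen)Cl (3 mol %; salen = N,N'-bis(3,5-di-tert-butylsalicylidene)cyclohexane-1,2-diaminate), 4-phenylpyridine N-oxide (0.2 equiv), aq. NaOCl buffered with Na2HPO4 to pH 11.3, CH2Cl2, 0 °C; filtration through basic Al2O3
Reagents that add atoms: sodium hypochlorite [Na+].[O-]Cl
Why: Jacobsen–Katsuki epoxidation of the ideal substrate class (cis, aryl-conjugated, gem-dimethyl-flanked cyclic alkene); the (R,R) ligand on trivalent manganese is known to deliver oxygen to the face of 2,2-dimethylchromenes that sets both C3 and C4 as R, and the basic two-phase medium spares the acid-labile epoxide and keeps hypochlorite away from the methyl ketone.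

Step 4
Reactants: 6 (3R,4R)-6-acetyl-3,4-epoxy-7-methoxy-2,2-dimethylchroman; 7 4-methoxybenzyl alcohol
Product: 9 1-[(3R,4S)-3-hydroxy-7-methoxy-4-(4-methoxybenzyloxy)-2,2-dimethylchroman-6-yl]ethanone (trans), via sodium alkoxide 8 (not isolated)
Conditions: 7 (5 equiv), NaH (0.3 equiv), THF, 0 °C → rt; water quench
Reagents that add atoms: sodium hydride [Na+].[H-] (its sodium stays only in 8)
Why: Base-catalysed SN2 alcoholysis of an epoxide, in which 8 attacks benzylic C4 (C3 is neopentylic) from the face opposite the oxirane oxygen, inverting C4 to S while C3 keeps its C–O bond and R configuration, so only the trans isomer should form; acid catalysis is avoided because a C4 cation stabilised by O1 and the 7-methoxy group would allow syn capture and 7 would self-condense.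

Step 5
Reactants: 9 1-[(3R,4S)-3-hydroxy-7-methoxy-4-(4-methoxybenzyloxy)-2,2-dimethylchroman-6-yl]ethanone
Product: 12 1-[(2R,3S)-6-methoxy-3-(4-methoxybenzyloxy)-2-(prop-1-en-2-yl)-2,3-dihydro-1-benzofuran-5-yl]ethanone (trans), via triflate 10 (not isolated), via oxiranium ion 11 (not isolated)
Conditions: Tf2O (1.05 equiv), 2,6-di-tert-butyl-4-methylpyridine (3 equiv), CH2Cl2, −78 → 0 °C, then rt; aq. NaHCO3 quench
Reagents that add atoms: triflic anhydride O=S(=O)(OS(=O)(=O)C(F)(F)F)C(F)(F)F (its triflyl group stays only in 10)
Why: The C3 hydroxyl is O-triflated to 10, whose diequatorial half-chair holds the C3–OTf bond antiperiplanar to the ring C2–O1 bond, so O1 attacks C3 from the rear and expels triflate to give the bridged oxiranium ion 11, which opens at its tertiary carbon while the hindered pyridine takes a methyl proton. The closest known reaction type is the aryloxy 1,2-shift (ring contraction) of activated 2,2-dimethylchroman-3-ols to 2-isopropenyl-2,3-dihydrobenzofurans, the counterpart of the pyranoside-to-furanoside contraction of equatorial sulfonates next to the ring oxygen. The three-membered ring of 11 closes in the 3-exo-tet mode, and the five-membered ring O1–C2–C3–C3a–C7a of 12 is what remains of the bicycle once the O1–C(CH3)2 bond has broken. The new stereocentre C2 (R) is controlled by stereospecific inversion at chroman C3, and because chroman C4 is untouched and becomes C3 (S), the trans chromanol maps onto the trans dihydrobenzofuran. The step needs O1 migration to beat the shift of aryl carbon C4a, participation of the C4 ether oxygen, methyl migration and E2 loss, and the substrate secures this because the diequatorial conformer places only ring bonds behind the leaving group, C3 lies near the nodal plane of the fused arene so no phenonium-type help is available, the trans arrangement leaves no antiperiplanar hydrogen, and the gem-dimethyl carbon can carry the developing charge. Chemoselectivity for the alcohol over enol triflation of the acetyl group rests on one equivalent of Tf2O at low temperature, and the terminal alkene results because only methyl C–H bonds can align with the breaking C–O bond of 11, whereas the C2–H bond is held nearly orthogonal to it.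

Step 6
Reactants: 12 1-[(2R,3S)-6-methoxy-3-(4-methoxybenzyloxy)-2-(prop-1-en-2-yl)-2,3-dihydro-1-benzofuran-5-yl]ethanone
Product: 13 1-[(2R,3S)-3-hydroxy-6-methoxy-2-(prop-1-en-2-yl)-2,3-dihydro-1-benzofuran-5-yl]ethanone
Conditions: DDQ (1.2 equiv), CH2Cl2/aq. NaH2PO4–Na2HPO4 buffer (pH 7) 10:1, 0 °C; used directly in step 10
Reagents that add atoms: none
Why: Oxidative cleavage of a 4-methoxybenzyl ether, in which DDQ abstracts hydride from the electron-rich anisyl CH2 rather than from the C3–H of the acetyl-deactivated benzofuran ring; the buffer neutralises the hydroquinone so the benzylic 3-ol does not dehydrate to the benzofuran, and both stereocentres are untouched.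

Step 7
Reactants: 14 methyl but-2-ynoate
Product: 16 methyl (Z)-2-(hydroxymethyl)but-2-enoate, via vinylalane 15 (not isolated)
Conditions: i-Bu2AlH (1.3 equiv), N-methylmorpholine N-oxide (2 equiv), THF, 0 °C; 14, 0 °C; CH2O gas (cracked paraformaldehyde), 0 °C → rt; aq. potassium sodium tartrate
Reagents that add atoms: formaldehyde C=O; diisobutylaluminium hydride CC(C)C[AlH]CC(C)C (its aluminium stays only in 15)
Why: Vinylalumination (syn hydroalumination of an ynoate, then carbonyl addition), in which the amine-oxide-complexed hydride adds H to the β-carbon and Al to the α-carbon on the same face without touching the ester, and the C–Al bond adds to formaldehyde with retention, so CH3 and CO2CH3 end up cis (Z).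

Step 8
Reactants: 16 methyl (Z)-2-(hydroxymethyl)but-2-enoate
Product: 17 (Z)-2-(hydroxymethyl)but-2-enoic acid (sarracinic acid)
Conditions: LiOH (2 equiv), THF/H2O 3:1, 0 °C → rt; 1 M HCl to pH 3
Reagents that add atoms: lithium hydroxide [Li+].[OH-]
Why: Ester saponification by acyl–oxygen cleavage at ambient temperature, mild enough that the Z alkene should not equilibrate by conjugate addition–elimination.

Step 9
Reactants: 17 (Z)-2-(hydroxymethyl)but-2-enoic acid
Product: 18 (Z)-2-(acetoxymethyl)but-2-enoic acid (O-acetylsarracinic acid)
Conditions: Ac2O (1.5 equiv), pyridine, CH2Cl2, 0 °C → rt; aqueous work-up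
Reagents that add atoms: acetic anhydride CC(=O)OC(C)=O
Why: O-Acetylation of the primary allylic alcohol; any mixed anhydride formed at the carboxyl group is hydrolysed during the aqueous work-up, and no strongly nucleophilic catalyst is present that could attack the enoate.

Step 10
Reactants: 13 1-[(2R,3S)-3-hydroxy-6-methoxy-2-(prop-1-en-2-yl)-2,3-dihydro-1-benzofuran-5-yl]ethanone; 18 (Z)-2-(acetoxymethyl)but-2-enoic acid
Product: 20 (2R,3S)-5-acetyl-6-methoxy-2-(prop-1-en-2-yl)-2,3-dihydro-1-benzofuran-3-yl (Z)-2-(acetoxymethyl)but-2-enoate (target), via mixed anhydride 19 (not isolated)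
Conditions: 18 (1.5 equiv), 2,4,6-trichlorobenzoyl chloride (1.5 equiv), Et3N (1.5 equiv), toluene, rt, filter; then 13, solid NaHCO3 (5 equiv), toluene, 65 °C, no DMAP
Reagents that add atoms: 2,4,6-trichlorobenzoyl chloride O=C(Cl)c1c(Cl)cc(Cl)cc1Cl (its aroyl group stays only in 19)
Why: Yamaguchi-type mixed-anhydride esterification in the catalyst-free variant used for angelate-type Z acids, in which the alcohol attacks the unhindered enoyl carbonyl of 19 directly, so no acylpyridinium forms that could suffer conjugate addition (Z to E drift) or SN2′ loss of acetate; NaHCO3 takes up the liberated acid so the benzylic C3–O bond is not ionised, and both ring stereocentres are untouched.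

Compound list
1 | 1-(4-hydroxy-2-methoxyphenyl)ethanone | CC(=O)c1ccc(O)cc1OC | starting material
2 | 3-chloro-3-methylbut-1-yne | CC(C)(Cl)C#C | starting material
3 | 1-[2-methoxy-4-(2-methylbut-3-yn-2-yloxy)phenyl]ethanone | CC(=O)c1ccc(OC(C)(C)C#C)cc1OC | intermediate
4 | 1-[4-hydroxy-2-methoxy-5-(3-methylbuta-1,2-dien-1-yl)phenyl]ethanone (allenylphenol, not isolated) | CC(=O)c1cc(C=C=C(C)C)c(O)cc1OC | intermediate
5 | encecalin, 6-acetyl-7-methoxy-2,2-dimethyl-2H-chromene | CC(=O)c1cc2c(cc1OC)OC(C)(C)C=C2 | intermediate
6 | (3R,4R)-6-acetyl-3,4-epoxy-7-methoxy-2,2-dimethylchroman | CC1(C)Oc2cc(OC)c(C(C)=O)cc2[C@H]2O[C@H]21 | intermediate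
7 | 4-methoxybenzyl alcohol | COc1ccc(CO)cc1 | starting material
8 | sodium 4-methoxybenzyl oxide (not isolated) | COc1ccc(C[O-])cc1.[Na+] | intermediate
9 | 1-[(3R,4S)-3-hydroxy-7-methoxy-4-(4-methoxybenzyloxy)-2,2-dimethylchroman-6-yl]ethanone, trans | CC1(C)Oc2cc(OC)c(C(C)=O)cc2[C@H](OCc2ccc(OC)cc2)[C@H]1O | intermediate
10 | (3R,4S)-6-acetyl-7-methoxy-4-(4-methoxybenzyloxy)-2,2-dimethylchroman-3-yl triflate (not isolated) | CC1(C)Oc2cc(OC)c(C(C)=O)cc2[C@H](OCc2ccc(OC)cc2)[C@H]1OS(=O)(=O)C(F)(F)F | intermediate
11 | bridged oxiranium ion, O1 bonded to C8a, to the C(CH3)2 carbon and to former chroman C3, triflate counter-ion (not isolated) | CC1(C)[O+]2c3cc(OC)c(C(C)=O)cc3[C@H](OCc3ccc(OC)cc3)[C@@H]12 | intermediate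
12 | 1-[(2R,3S)-6-methoxy-3-(4-methoxybenzyloxy)-2-(prop-1-en-2-yl)-2,3-dihydro-1-benzofuran-5-yl]ethanone, trans | C=C(C)[C@H]1Oc2cc(OC)c(C(C)=O)cc2[C@@H]1OCc1ccc(OC)cc1 | intermediate
13 | 1-[(2R,3S)-3-hydroxy-6-methoxy-2-(prop-1-en-2-yl)-2,3-dihydro-1-benzofuran-5-yl]ethanone, trans | C=C(C)[C@H]1Oc2cc(OC)c(C(C)=O)cc2[C@@H]1O | intermediate
14 | methyl but-2-ynoate | CC#CC(=O)OC | starting material
15 | methyl (E)-2-(diisobutylalumanyl)but-2-enoate (not isolated) | C/C=C(/[Al](CC(C)C)CC(C)C)C(=O)OC | intermediate
16 | methyl (Z)-2-(hydroxymethyl)but-2-enoate | C/C=C(/CO)C(=O)OC | intermediate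
17 | (Z)-2-(hydroxymethyl)but-2-enoic acid | C/C=C(/CO)C(=O)O | intermediate
18 | (Z)-2-(acetoxymethyl)but-2-enoic acid | C/C=C(/COC(C)=O)C(=O)O | intermediate
19 | (Z)-2-(acetoxymethyl)but-2-enoic 2,4,6-trichlorobenzoic anhydride (not isolated) | C/C=C(/COC(C)=O)C(=O)OC(=O)c1c(Cl)cc(Cl)cc1Cl | intermediate
20 | (2R,3S)-5-acetyl-6-methoxy-2-(prop-1-en-2-yl)-2,3-dihydro-1-benzofuran-3-yl (Z)-2-(acetoxymethyl)but-2-enoate | C=C(C)[C@H]1Oc2cc(OC)c(C(C)=O)cc2[C@@H]1OC(=O)/C(=C\C)COC(C)=O | target

Total step count: 10. Longest linear sequence: 7 (steps 1–6 and 10); the side chain takes steps 7–9.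

Steps most likely to fail

Step 5.
- **Risks:** the acetyl group para to O1 weakens the migrating oxygen. A semipinacol-type shift of aryl carbon C4a, pushed by the C4 ether oxygen, may therefore compete. So may participation of that ether oxygen after ring flip, enol triflation of the ketone, or loss of the wrong proton.
- **Fallback:** it sets out from 9 and comes back at 12.
  - MsCl and Et3N in CH2Cl2 at 0 °C should give the isolable mesylate F1.
  - Heating it in aqueous 2,2,2-trifluoroethanol over CaCO3 runs the O1 shift as a buffered solvolysis. Water captures the bridged ion at the tertiary carbon and gives the tertiary carbinol F2.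
  - Dehydration with the Burgess reagent in toluene at 50 °C, which favours the six methyl hydrogens, then gives 12.
- **What changes:** rearrangement and alkene formation are separated, and no triflating agent meets the ketone.

Step 10.
- **Risks:** nucleophilic attack on the activated enoyl unit may cause Z to E isomerisation or SN2′ loss of acetate. Warming the doubly donor-activated benzylic alcohol may cause dehydration with aromatisation.
- **Fallback:** it sets out from 6 and 18 and comes back at 20, and the acid is never activated as an acyl donor.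
  - Cs2CO3 (0.3 equiv) converts part of 18 (2 equiv) into the cesium carboxylate F3.
  - F3 opens 6 at C4 with inversion in DMF at rt, buffered by the remaining acid, to give the trans hydroxy ester F4.
  - Tf2O and 2,6-di-tert-butyl-4-methylpyridine, as in step 5, should then contract the ring through the triflate F5 and give 20 directly.
- **Why it is only second choice:** after ring flip the ester carbonyl can reach the rear of C3 and intercept the triflate.

Step 4.
- **Risks:** the alkoxide may enolise the acetyl group and start aldol-type self-condensation, or the opening may be slow enough to let such processes take over.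
- **Fallback:** it sets out from 6 and 7 and comes back at 9, and it activates the electrophile instead of the nucleophile. Compound 6 is dissolved in a large excess of 7 (10 equiv, little CH2Cl2) with pyridinium p-toluenesulfonate (5 mol %) at −20 °C. The high alcohol concentration should favour rear-side capture of the loosened C4–O bond, and any material that has lost anti selectivity is removed by chromatography before the key step.

Further compounds
F1 | step 5 | (3R,4S)-6-acetyl-7-methoxy-4-(4-methoxybenzyloxy)-2,2-dimethylchroman-3-yl methanesulfonate | CC1(C)Oc2cc(OC)c(C(C)=O)cc2[C@H](OCc2ccc(OC)cc2)[C@H]1OS(C)(=O)=O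
F2 | step 5 | 1-[(2S,3S)-2-(2-hydroxypropan-2-yl)-6-methoxy-3-(4-methoxybenzyloxy)-2,3-dihydro-1-benzofuran-5-yl]ethanone, trans | CC(C)(O)[C@H]1Oc2cc(OC)c(C(C)=O)cc2[C@@H]1OCc1ccc(OC)cc1
F3 | step 10 | cesium (Z)-2-(acetoxymethyl)but-2-enoate | C/C=C(/COC(C)=O)C(=O)[O-].[Cs+]
F4 | step 10 | (3R,4S)-6-acetyl-3-hydroxy-7-methoxy-2,2-dimethylchroman-4-yl (Z)-2-(acetoxymethyl)but-2-enoate | CC1(C)Oc2cc(OC)c(C(C)=O)cc2[C@H](OC(=O)/C(=C\C)COC(C)=O)[C@H]1O
F5 | step 10 | (3R,4S)-6-acetyl-7-methoxy-2,2-dimethyl-3-(trifluoromethylsulfonyloxy)chroman-4-yl (Z)-2-(acetoxymethyl)but-2-enoate | CC1(C)Oc2cc(OC)c(C(C)=O)cc2[C@H](OC(=O)/C(=C\C)COC(C)=O)[C@H]1OS(=O)(=O)C(F)(F)F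
F0 | step 4 | none | none
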